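The earlier runs and the new flask were generated by integration from invented constants; scatter was added.

Theta is the flask to reckon from: like eta, it holds equal charges of starting material and reagent .

| flask | starting material | reagent | time |
|---|---|---|---|
| theta | 0.800 M | 0.800 M |  |
| zeta | 2.40 M | 0.800 M |  |
| epsilon | 0.800 M | 2.40 M |  |
| eta | 2.00 M | 2.00 M | 37 min |

| run | time / min | [target] / M |
|---|---|---|
| theta run | 4.6 | 0.024 |
| theta run | 9.2 | 0.083 |
| theta run | 14 | 0.138 |
| theta run | 18 | 0.197 |
| theta run | 23 | 0.242 |
| theta run | 28 | 0.293 |
| theta run | 32 | 0.311 |
| theta run | 37 | 0.354 |
| zeta run | 4.6 | 0.054 |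
| zeta run | 9.2 | 0.150 |
| zeta run | 14 | 0.269 |
| zeta run | 18 | 0.344 |
| zeta run | 23 | 0.437 |
| zeta run | 28 | 0.503 |
| zeta run | 32 | 0.550 |
| zeta run | 37 | 0.604 |
| epsilon run | 4.6 | 0.044 |
| epsilon run | 9.2 | 0.146 |
| epsilon run | 14 | 0.245 |
| epsilon run | 18 | 0.346 |
| epsilon run | 23 | 0.442 |
| epsilon run | 28 | 0.510 |
| epsilon run | 32 | 0.559 |
| epsilon run | 37 | 0.636 |

(each reading ± 0.006 M)

1. reaction order in [reagent] at the outset, round the charge of the theta run, defined at two percent of the starting material turned into target
2. reaction order in [starting material] at the outset, round the charge of the theta run, defined at two percent of the starting material turned into target (one fixed amount of target, the same in the runs compared)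
3. target in the eta run at 37 min, as a share of the starting material charged

- Overall: starting material + reagent -> target.
- Constant volume, constant temperature.
- What is held in complexes is read along with the free species.
- "The second partner" is reagent.
- An order is taken over about fifteen percent of the charge, up and down.

I went to eta by two ways. The first used the charges. At 9.2 min, zeta's larger charge of starting material gave 1.81 times theta's target, and epsilon's larger charge of reagent gave 1.76 times. Read at one time, not at one amount of target, these are orders of 0.539 in starting material and 0.514 in reagent. Their sum is 1.05. Scaling theta's last reading by that total order put eta at 46.4%.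

The second way used the decline. Suppose the rate is κ[S][R], with S the starting material and R the reagent. With equal charges S₀, target x then obeys x/(S₀ − x) = κS₀t. So I defined the clock κ: target made, divided by the charge, the charge less target and the time. Theta's last reading gave 0.0268 M⁻¹ min⁻¹. At eta's charge, that gave 66.5%.

The ways parted by 20 percentage points, so I asked theta which one cheats. Its mean rate fell from 0.0116 M min⁻¹ to 6.78 mM min⁻¹ while the charge less target fell from 0.610 M to 0.477 M. That reads as a total order in time of 2.16, a rough reading, but closer to the clock's 2 than to 1.05. I committed to the clock and to 66.5%.

The forecast gave 0.45 in reagent, 0.45 in starting material and 51% for eta, saying “This fits saturation in both”. The orders round theta's charge came to 0.46 in reagent and 0.49 in starting material, and eta gave 70.7%, which is 4.2 points above my figure.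

    starting material ⇌ intermediate + by-product (0.09540 min⁻¹, 0.3042 M⁻¹ min⁻¹)
    intermediate + reagent → target (0.08340 M⁻¹ min⁻¹)
    starting material + reagent ⇌ idle substrate-reagent adduct, settled at all times (0.5450 M⁻¹)
    starting material + reagent + target → 2 target (0.06360 M⁻² min⁻¹)

Eta's own clock comes to 0.0325 M⁻¹ min⁻¹, against 0.0268 M⁻¹ min⁻¹ from theta. In eta, starting material split from the outset into intermediate and by-product, and the intermediate took up reagent to give target, with idle substrate-reagent adduct standing beside them. Once target stood in the flask, starting material and reagent also went to target on it. Carried to zeta, with its unequal charges, theta's clock puts target at a quarter of the starting material charged at 25.6 min, and zeta reached it at 35.9 min.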